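**Retrosynthetic overview**

1. Numbering as in benzofuran (O1, C2 carbinol-bearing CH, C3, C3a quaternary, C4 C=O, C5 isobutyryl, C6 C–OH, C7 prenyl, C7a). In ring A the bonds C3a–C4 and C5–C6 are a [4+2] retron (diene C3a=C7a–C7=C6, dienophile C4≡C5). The tertiary oxygen of the C2 side chain lies on the same face of the dihydrofuran ring as C4, four atoms from C3a, so it can carry the dienophile as an ynol ether.
2. Target ⇐ acid hydrolysis ⇐ tricyclic adduct (C6 silyl methyl ketal, C4–O–CMe2 bridge) ⇐ intramolecular Diels–Alder of a silyl ketene acetal diene tethered to an alkoxy ynone. Ring A and the six-membered oxa-bridge close together, ring A is the last ring formed, and the bridge is then cleaved.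
3. Precursor ⇐ ynone installed last on a dichlorovinyl ether, after the ester has been turned into the silyl ketene acetal ⇐ 2-alkylideneoxolane ester (dihydrofuran ring, formed first) ⇐ β-keto ester dianion + (S)-epoxide.
4. Epoxide ⇐ (S)-glycerate acetonide (source of C2), MeMgBr, trichloroethylene; β-keto ester ⇐ Claisen self-condensation of methyl 5-methylhex-4-enoate.

Key step: step 10

Remark: compounds 11–13 are carried as isomer mixtures at C3a and C7 (and at the exocyclic alkene of 13); both carbons become sp2 in diene 15, so these elements are left undefined in the SMILES.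

**Route**

Step 1
Reactants: 1 methyl (4S)-2,2-dimethyl-1,3-dioxolane-4-carboxylate
Product: 2 2-[(4S)-2,2-dimethyl-1,3-dioxolan-4-yl]propan-2-ol
Conditions: MeMgBr (2.5 equiv), THF, 0 °C → rt; aq NH4Cl
Reagents that add atoms: methylmagnesium bromide, C[Mg]Br
Why: Double Grignard addition to the ester gives the tertiary carbinol whose oxygen becomes the tether atom; the acetonide-bearing stereocentre, which becomes C2 (S), is not touched.

Step 2
Reactants: 2 2-[(4S)-2,2-dimethyl-1,3-dioxolan-4-yl]propan-2-ol; 3 trichloroethylene
Product: 4 (4S)-4-(2-{[(E)-1,2-dichloroethenyl]oxy}propan-2-yl)-2,2-dimethyl-1,3-dioxolane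
Conditions: KH, THF, 0 °C; Cl2C=CHCl, −50 °C → rt
Reagents that add atoms: none
Why: Addition of the potassium alkoxide to dichloroacetylene formed in situ from trichloroethylene (dichlorovinyl ether route to ynol ethers) should give the E ether by anti addition; the substrate has no carbonyl group and no second hydroxyl, so neither enolate dichlorovinylation nor alkoxide migration can interfere.

Step 3
Reactants: 4 (4S)-4-(2-{[(E)-1,2-dichloroethenyl]oxy}propan-2-yl)-2,2-dimethyl-1,3-dioxolane
Product: 5 (2S)-3-{[(E)-1,2-dichloroethenyl]oxy}-3-methylbutane-1,2-diol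
Conditions: AcOH–H2O (4:1), 40 °C
Reagents that add atoms: none
Why: Acid-catalysed acetonide hydrolysis; the two chlorine atoms make the vinyl ether much less prone to C-protonation than an ordinary enol ether, so it should survive dilute acetic acid.

Step 4
Reactants: 5 (2S)-3-{[(E)-1,2-dichloroethenyl]oxy}-3-methylbutane-1,2-diol
Product: 7 (2S)-2-(2-{[(E)-1,2-dichloroethenyl]oxy}propan-2-yl)oxirane, via primary monotosylate 6 (not isolated)
Conditions: NaH (2.2 equiv), N-tosylimidazole, THF, 0 °C → rt
Reagents that add atoms: none
Why: Selective sulfonylation of the primary alkoxide followed by intramolecular Williamson displacement by the secondary alkoxide should give the terminal epoxide; the C–O bond at the stereocentre is never broken (retention), and with the tertiary oxygen etherified no Payne rearrangement is possible.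

Step 5
Reactants: 8 methyl 5-methylhex-4-enoate (2 equiv)
Product: 9 methyl 7-methyl-2-(3-methylbut-2-en-1-yl)-3-oxooct-6-enoate
Conditions: NaH, MeOH (cat.), THF, reflux; 1 M HCl
Reagents that add atoms: none
Why: Claisen self-condensation, driven by deprotonation of the product, assembles the chain C6–C7(prenyl)–C7a–C3a(prenyl) in one operation; the α-stereocentre needs no control because that carbon becomes sp2 later.

Step 6
Reactants: 9 methyl 7-methyl-2-(3-methylbut-2-en-1-yl)-3-oxooct-6-enoate; 7 (2S)-2-(2-{[(E)-1,2-dichloroethenyl]oxy}propan-2-yl)oxirane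
Product: 11 methyl (6S)-7-{[(E)-1,2-dichloroethenyl]oxy}-6-hydroxy-7-methyl-2,4-bis(3-methylbut-2-en-1-yl)-3-oxooctanoate, via keto ester dianion 10 (not isolated)
Conditions: NaH, THF, 0 °C; n-BuLi, 0 °C; then 7, BF3·OEt2, −78 °C; aq NH4Cl
Reagents that add atoms: none
Why: γ-Alkylation of the β-keto ester dianion by Lewis-acid-assisted opening of the terminal epoxide at its CH2 carbon forms C3–C3a without touching the epoxide stereocentre (future C2); the new centre at C3a forms unselectively and is erased in step 8, and at −78 °C the delocalised dianion should not dehydrochlorinate the vinyl ether, whose vinylic hydrogen is syn to the chlorine that would have to leave.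

Step 7
Reactants: 11 methyl (6S)-7-{[(E)-1,2-dichloroethenyl]oxy}-6-hydroxy-7-methyl-2,4-bis(3-methylbut-2-en-1-yl)-3-oxooctanoate
Product: 13 methyl 2-[(5S)-5-(2-{[(E)-1,2-dichloroethenyl]oxy}propan-2-yl)-3-(3-methylbut-2-en-1-yl)oxolan-2-ylidene]-5-methylhex-4-enoate, via cyclic hemiketal 12 (not isolated)
Conditions: pyridinium p-toluenesulfonate (cat.), PhMe, 4 Å MS, 80 °C
Reagents that add atoms: none
Why: Acid-catalysed cyclodehydration of the γ-hydroxy β-keto ester through its five-membered hemiketal closes O1–C7a and should give the push–pull 2-alkylideneoxolane (vinylogous carbonate); C2 is not involved, and the isomers at C3a and at the new alkene converge in the next step.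

Step 8
Reactants: 13 methyl 2-[(5S)-5-(2-{[(E)-1,2-dichloroethenyl]oxy}propan-2-yl)-3-(3-methylbut-2-en-1-yl)oxolan-2-ylidene]-5-methylhex-4-enoate
Product: 15 O-tert-butyldimethylsilyl O-methyl ketene acetal of 13 (diene C3a=C7a–C7=C6 in a 4,5-dihydrofuran; dichlorovinyl ether unchanged), via lithium dienolate 14 (not isolated)
Conditions: LiN(iPr)2, THF–DMPU, −78 °C; TBSCl, −78 → 0 °C; pentane, cold aq NaHCO3
Reagents that add atoms: tert-butyldimethylsilyl chloride, CC(C)(C)[Si](C)(C)Cl
Why: γ-Deprotonation of the vinylogous carbonate at C3a (or α-deprotonation at C7 of any deconjugated isomer) and O-silylation of the ester dienolate (vinylketene silyl acetal formation) should give one diene from all isomers of 13 and remove the ester carbonyl before the organolithium step; the amide base should leave the dichlorovinyl ether alone at −78 °C.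

Step 9
Reactants: 15 O-tert-butyldimethylsilyl O-methyl ketene acetal of 13; 16 N-methoxy-N-methylisobutyramide
Product: 18 silyl ketene acetal diene tethered to the alkoxy ynone (as 15 but bearing CMe2–O–C≡C–C(=O)CHMe2 in place of the dichlorovinyl ether), via lithium alkoxyacetylide 17 (not isolated)
Conditions: n-BuLi (2.2 equiv), THF, −78 °C; 16, −78 → −30 °C; pentane, cold aq NaHCO3; kept at or below 0 °C
Reagents that add atoms: none
Why: Dehydrochlorination and chlorine–lithium exchange convert the dichlorovinyl ether into the lithium alkoxyacetylide, which is acylated by the N-methoxy-N-methylamide (Weinreb ketone synthesis); the silyl ketene acetal should be inert to butyllithium at −78 °C, and the ynone appears only on the cold, weakly basic quench that collapses the tetrahedral adduct, when no base or nucleophile is left.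

Step 10
Reactants: 18 silyl ketene acetal diene tethered to the alkoxy ynone
Product: 19 tricyclic cycloadduct (ring A cyclohexa-1,4-diene; C6 carries OMe and OSi(tBu)Me2; C4 bridged through oxygen to the CMe2 carbon on C2; C5 isobutyryl)
Conditions: PhMe, 0 → 45 °C (base-washed glass)
Reagents that add atoms: none
Why: Proposed new method: an intramolecular [4+2] cycloaddition of a 3-alkoxy-1-methoxy-1-silyloxy diene with an alkoxy ynone held on a four-atom ynol-ether tether is not known; the closest known reaction types are intermolecular Diels–Alder reactions of 1-alkoxy-1-silyloxy dienes with alkynones and oxygen-tethered intramolecular Diels–Alder reactions. The diene is most nucleophilic at C3a and the ynone most electrophilic at its oxygen-bearing carbon C4, so C3a–C4 should form first (6-exo-dig, vinylogous Mukaiyama–Michael-like) and the allenolate so formed should then close C5–C6 onto the silyloxycarbenium ion, a sequence that may merge into an asynchronous concerted cycloaddition and that does not need the fully planar s-cis diene disfavoured by the inward prenyl on C3a. Ring A is closed as the six-membered ring of the [4+2] process itself, and the six-membered oxa-bridge C3a–C3–C2–CMe2–O–C4 is closed by the tether in the first bond-forming event, giving the 3,6-dioxabicyclo[3.2.1]octane unit. C3a is set by the tether: anchored at C2 and only four atoms long, it can bring C4 only to the face of C3a on which the C2 side chain lies, so C4 ends cis to that side chain and prenyl trans, as in the target (C6 is also stereogenic in 19 but is erased in step 11). The step needs C3a–C4/C5–C6 regiochemistry, which the matched polarisation and the tether length should secure (bonding of C4 to C7 would need a bridged seven-membered ring), and it needs to outrun the retro-ene loss of the tertiary alkyl group from the ynol ether, which is why it is run neutral and at or below 45 °C.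

Step 11
Reactants: 19 tricyclic cycloadduct
Product: 21 (2S,3aS)-6-hydroxy-2-(2-hydroxypropan-2-yl)-3a,7-bis(3-methylbut-2-en-1-yl)-5-(2-methylpropanoyl)-3,3a-dihydro-1-benzofuran-4(2H)-one (target), via bridged trione 20 (not isolated)
Conditions: 1 M aq HCl, THF, 0 °C → rt
Reagents that add atoms: water, O
Why: Acid hydrolysis should first collapse the silyl methyl ketal at C6 to the ketone and then open the strained bridging vinylogous ester by addition of water at C4 and loss of the tertiary alcohol, leaving the enolised triketone; the unstrained dihydrofuran vinylogous ester is retained and neither stereocentre is involved.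

**Compound list**

1 | methyl (4S)-2,2-dimethyl-1,3-dioxolane-4-carboxylate | COC(=O)[C@@H]1COC(C)(C)O1 | starting material
2 | 2-[(4S)-2,2-dimethyl-1,3-dioxolan-4-yl]propan-2-ol | CC(C)(O)[C@@H]1COC(C)(C)O1 | intermediate
3 | trichloroethylene | ClC=C(Cl)Cl | starting material
4 | (4S)-4-(2-{[(E)-1,2-dichloroethenyl]oxy}propan-2-yl)-2,2-dimethyl-1,3-dioxolane | Cl/C=C(/Cl)OC(C)(C)[C@@H]1COC(C)(C)O1 | intermediate
5 | (2S)-3-{[(E)-1,2-dichloroethenyl]oxy}-3-methylbutane-1,2-diol | Cl/C=C(/Cl)OC(C)(C)[C@@H](O)CO | intermediate
6 | (2S)-3-{[(E)-1,2-dichloroethenyl]oxy}-2-hydroxy-3-methylbutyl 4-methylbenzenesulfonate | Cl/C=C(/Cl)OC(C)(C)[C@@H](O)COS(=O)(=O)c1ccc(C)cc1 | intermediate (not isolated)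
7 | (2S)-2-(2-{[(E)-1,2-dichloroethenyl]oxy}propan-2-yl)oxirane | Cl/C=C(/Cl)OC(C)(C)[C@@H]1CO1 | intermediate
8 | methyl 5-methylhex-4-enoate | COC(=O)CCC=C(C)C | starting material
9 | methyl 7-methyl-2-(3-methylbut-2-en-1-yl)-3-oxooct-6-enoate | COC(=O)C(CC=C(C)C)C(=O)CCC=C(C)C | intermediate
10 | sodium lithium bis-enolate (dianion) of 9 | COC(O[Na])=C(CC=C(C)C)C(O[Li])=CCC=C(C)C | intermediate (not isolated)
11 | methyl (6S)-7-{[(E)-1,2-dichloroethenyl]oxy}-6-hydroxy-7-methyl-2,4-bis(3-methylbut-2-en-1-yl)-3-oxooctanoate | COC(=O)C(CC=C(C)C)C(=O)C(CC=C(C)C)C[C@H](O)C(C)(C)O/C(Cl)=C\Cl | intermediate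
12 | methyl 2-[(5S)-5-(2-{[(E)-1,2-dichloroethenyl]oxy}propan-2-yl)-2-hydroxy-3-(3-methylbut-2-en-1-yl)oxolan-2-yl]-5-methylhex-4-enoate (cyclic hemiketal of 11) | COC(=O)C(CC=C(C)C)C1(O)O[C@H](C(C)(C)O/C(Cl)=C\Cl)CC1CC=C(C)C | intermediate (not isolated)
13 | methyl 2-[(5S)-5-(2-{[(E)-1,2-dichloroethenyl]oxy}propan-2-yl)-3-(3-methylbut-2-en-1-yl)oxolan-2-ylidene]-5-methylhex-4-enoate | COC(=O)C(CC=C(C)C)=C1O[C@H](C(C)(C)O/C(Cl)=C\Cl)CC1CC=C(C)C | intermediate
14 | lithium dienolate of 13 (O-lithio ketene acetal, C7a=C3a in the ring) | CC(C)=CCC(=C(OC)O[Li])C1=C(CC=C(C)C)C[C@@H](C(C)(C)O/C(Cl)=C\Cl)O1 | intermediate (not isolated)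
15 | tert-butyl({1-methoxy-5-methyl-2-[(5S)-5-(2-{[(E)-1,2-dichloroethenyl]oxy}propan-2-yl)-3-(3-methylbut-2-en-1-yl)-4,5-dihydrofuran-2-yl]hexa-1,4-dien-1-yl}oxy)dimethylsilane | CC(C)=CCC(=C(OC)O[Si](C)(C)C(C)(C)C)C1=C(CC=C(C)C)C[C@@H](C(C)(C)O/C(Cl)=C\Cl)O1 | intermediate
16 | N-methoxy-N-methylisobutyramide | CON(C)C(=O)C(C)C | starting material
17 | lithium alkoxyacetylide (as 15, side chain CMe2–O–C≡C–Li) | CC(C)=CCC(=C(OC)O[Si](C)(C)C(C)(C)C)C1=C(CC=C(C)C)C[C@@H](C(C)(C)OC#C[Li])O1 | intermediate (not isolated)
18 | silyl ketene acetal diene tethered to the alkoxy ynone (as 15, side chain CMe2–O–C≡C–C(=O)CHMe2; S at the carbinol-bearing ring carbon) | CC(C)=CCC(=C(OC)O[Si](C)(C)C(C)(C)C)C1=C(CC=C(C)C)C[C@@H](C(C)(C)OC#CC(=O)C(C)C)O1 | intermediate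
19 | tricyclic cycloadduct: ring A cyclohexa-1,4-diene, C6(OMe)(OSi(tBu)Me2), C4–O–CMe2 bridge to C2, configuration at C2 and C3a as in the target | CC(C)=CCC1=C2O[C@H](C(C)(C)O3)C[C@]2(CC=C(C)C)C3=C(C(=O)C(C)C)C1(OC)O[Si](C)(C)C(C)(C)C | intermediate
20 | bridged trione: as 19 but C6=O | CC(C)=CCC1=C2O[C@H](C(C)(C)O3)C[C@]2(CC=C(C)C)C3=C(C(=O)C(C)C)C1=O | intermediate (not isolated)
21 | (2S,3aS)-6-hydroxy-2-(2-hydroxypropan-2-yl)-3a,7-bis(3-methylbut-2-en-1-yl)-5-(2-methylpropanoyl)-3,3a-dihydro-1-benzofuran-4(2H)-one | CC(C)=CCC1=C2O[C@H](C(C)(C)O)C[C@]2(CC=C(C)C)C(=O)C(C(=O)C(C)C)=C1O | target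

**Step count and risks**

Total steps: 11. Longest linear sequence: 10 (steps 1–4 and 6–11; step 5 is the side branch).

Step 10 (new method). What may go wrong: the ring-forming bonds are made too slowly, so that thermal retro-ene loss of the tertiary alkyl group from the ynol ether or adventitious hydrolysis of the ketene acetal takes over, or the sequence halts after the first C–C bond. Fallback with known reaction types, setting out from 18 and coming back at 21: anhydrous fluoride ((Me2N)3S+ Me3SiF2−, THF, −78 °C) desilylates 18 to the free dienolate, which should add through C3a to the tethered ynone (intramolecular Michael addition, 6-exo-dig; the tether again fixes C3a), and protonation gives the oxa-bridged Michael adduct F1. Dilute HCl in aqueous THF then hydrolyses its bridging vinylogous ester to the hydroxy β-diketone ester F2. A Dieckmann condensation (KOtBu, THF, 0 °C → rt) of the β-diketone carbon C5 onto the methyl ester C6 closes ring A and gives 21.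

Step 9. What may go wrong: butyllithium attacks silicon, or the quench that frees the ynone also hydrolyses the ketene acetal, so that 18 is not obtained intact. Fallback, setting out from 13 and coming back at 18: the order of events is reversed. Compound 13 is first converted into its lithium dienolate (LiN(iPr)2, THF, −78 °C), which shields the ester while n-BuLi and then 16 build the ynone. A neutral quench gives the stable methyl ester ynone F3. Soft enolisation at the doubly activated C7–H (TBSOTf, Et3N, CH2Cl2, −78 °C) then puts the silyl group on last and gives 18.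

Step 6. What may go wrong: the hindered secondary carbanion of 10 opens the epoxide too slowly, and proton transfer or attack on the chlorinated vinyl ether competes. Fallback, setting out from 7 and coming back at 11: two separate enolate steps replace the dianion. The diethylaluminium enolate of 8 (LiN(iPr)2; Et2AlCl, THF, −78 → −20 °C) opens 7 at its CH2 carbon and the hydroxy ester lactonises on acidic work-up to the α-prenyl γ-lactone F4. Addition of the lithium enolate of 8 to the lactone carbonyl (crossed Claisen-type acylation, THF, −78 °C) then gives 11, in equilibrium with its hemiketal 12, which enters step 7.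

**Further compounds**

F1 | step 10 | oxa-bridged Michael adduct: methyl ester on exocyclic C7=C7a, C3a bonded to C4, C4(=CH–C(=O)CHMe2)–O–CMe2 bridge to C2 | CC(C)=CCC(C(=O)OC)=C2O[C@H](C(C)(C)O3)C[C@]2(CC=C(C)C)C3=CC(=O)C(C)C
F2 | step 10 | hydroxy β-diketone ester: as F1 but C4=O, C5H2 and free CMe2OH | CC(C)=CCC(C(=O)OC)=C2O[C@H](C(C)(C)O)C[C@]2(CC=C(C)C)C(=O)CC(=O)C(C)C
F3 | step 9 | methyl 5-methyl-2-[(5S)-5-{2-[(4-methyl-3-oxopent-1-yn-1-yl)oxy]propan-2-yl}-3-(3-methylbut-2-en-1-yl)-4,5-dihydrofuran-2-yl]hex-4-enoate | COC(=O)C(CC=C(C)C)C1=C(CC=C(C)C)C[C@@H](C(C)(C)OC#CC(=O)C(C)C)O1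
F4 | step 6 | (5S)-5-(2-{[(E)-1,2-dichloroethenyl]oxy}propan-2-yl)-3-(3-methylbut-2-en-1-yl)oxolan-2-one | O=C1O[C@H](C(C)(C)O/C(Cl)=C\Cl)CC1CC=C(C)C
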